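**Retrosynthetic overview**

1. Both flavan units are the same (2R)-2-aryl-3-oxy-7,8-dioxygenated chroman, so one monomer (10) is made once and used twice. The interflavan bond C4(upper)–C6(lower) is cut to the C4 ketone 11 and a C6 aryl metal from bromide 13; the upper C4–H is put in last (hydride trans to the axial 3-oxygen), which should make the upper ring all-cis.
2. Monomer: ring C is opened at C3–C4, giving cyclic enol ether 8 and then diene 7 (ring-closing metathesis); syn hydroboration of 8 anti to the C2 aryl sets C3 and C4 together (2,3-cis-3,4-trans).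
3. Feature used: in ring C, C3 and C4 are neighbouring oxygen-bearing carbons, C4 attached to aryl carbon C4a and C3 to the O1–C2 ether link. Each is a former carbonyl carbon (C4 the formyl carbon of a salicylaldehyde, C3 the ester carbonyl of an O-aryl mandelate), so C3=C4 is an enol-ether olefin that metathesis can close and whose oxygen steers boron to C4.
4. C2 is the only stereocentre brought in from outside: asymmetric carbene O–H insertion of aryl diazoacetate 5 into phenol 2.
5. Ring order: rings A and B are purchased arenes; ring C of the monomer is formed in step 6 and becomes ring C of the lower unit (via 12, 13) and of the upper unit (via 11); no other ring is formed.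

Key step: step 6

Remark: the ligand antipode that gives the R ester 6 in step 4 is meant throughout; R/S letters at C3 and C4 change along the route only because substituent priorities change, the geometry is carried through unchanged.

**Route**

Step 1
Reactants: 1 2,3,4-trihydroxybenzaldehyde
Product: 2 3,4-bis(benzyloxy)-2-hydroxybenzaldehyde
Conditions: BnBr (2.1 equiv), K2CO3 (2.2 equiv), DMF, 25 °C
Reagents that add atoms: benzyl bromide, BrCc1ccccc1
Why: Williamson etherification; the 2-hydroxyl is hydrogen-bonded to the formyl group and is the least nucleophilic, so only O3 and O4 should be benzylated.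

Step 2
Reactants: 3 (3,4-dihydroxyphenyl)acetic acid
Product: 4 benzyl 2-[3,4-bis(benzyloxy)phenyl]acetate
Conditions: BnBr (3.3 equiv), K2CO3 (3.5 equiv), DMF, 60 °C
Reagents that add atoms: benzyl bromide, BrCc1ccccc1
Why: Williamson etherification of both phenols and O-alkylation of the carboxylate in one operation.

Step 3
Reactants: 4 benzyl 2-[3,4-bis(benzyloxy)phenyl]acetate
Product: 5 benzyl 2-[3,4-bis(benzyloxy)phenyl]-2-diazoacetate
Conditions: 4-acetamidobenzenesulfonyl azide (1.3 equiv), DBU (1.5 equiv), MeCN, 0 to 25 °C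
Reagents that add atoms: 4-acetamidobenzenesulfonyl azide, CC(=O)Nc1ccc(cc1)S(=O)(=O)N=[N+]=[N-]
Why: Regitz diazo transfer to the benzylic ester enolate, standard for aryl acetates including electron-rich ones.

Step 4
Reactants: 2 3,4-bis(benzyloxy)-2-hydroxybenzaldehyde; 5 benzyl 2-[3,4-bis(benzyloxy)phenyl]-2-diazoacetate
Product: 6 benzyl (2R)-2-[3,4-bis(benzyloxy)phenyl]-2-[2,3-bis(benzyloxy)-6-formylphenoxy]acetate
Conditions: Pd(PhCN)2Cl2 (5 mol%), chiral 7,7′-bis(4-phenyloxazolin-2-yl)-1,1′-spirobiindane ligand (6 mol%), Na[B(3,5-(CF3)2C6H3)4] (12 mol%), 5 Å molecular sieves, CHCl3, 25 °C, slow addition of 5 to 2 (1.2 equiv)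
Reagents that add atoms: none
Why: Asymmetric carbene O–H insertion into a phenol: the palladium carbene of the donor–acceptor diazo ester is captured by the phenol oxygen and the proton shift within the chiral metal-bound ylide sets C2 (the future C2 of both flavan units) as R.

Step 5
Reactants: 6 benzyl (2R)-2-[3,4-bis(benzyloxy)phenyl]-2-[2,3-bis(benzyloxy)-6-formylphenoxy]acetate
Product: 7 1,2-bis(benzyloxy)-3-{[(1R)-2-(benzyloxy)-1-[3,4-bis(benzyloxy)phenyl]prop-2-en-1-yl]oxy}-4-ethenylbenzene
Conditions: Cp2TiMe2 (5 equiv), toluene, 70 °C, dark; filtration through basic alumina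
Reagents that add atoms: dimethyltitanocene, C[Ti](C)(C1C=CC=C1)C1C=CC=C1
Why: Petasis methylenation of the aldehyde (to the styrene) and of the benzyl ester (to the benzyl enol ether) by titanocene methylidene through oxatitanacyclobutanes; the reagent is not basic, so the C2 centre next to the ester should not epimerise.

Step 6
Reactants: 7 1,2-bis(benzyloxy)-3-{[(1R)-2-(benzyloxy)-1-[3,4-bis(benzyloxy)phenyl]prop-2-en-1-yl]oxy}-4-ethenylbenzene
Product: 10 (2R,3R,4S)-3,7,8-tris(benzyloxy)-2-[3,4-bis(benzyloxy)phenyl]chroman-4-ol, via enol ether 8 (not isolated), via alkylborane 9 (not isolated)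
Conditions: RuCl2(=CHPh)(H2IMes)(PCy3) (second-generation Grubbs catalyst, 5 mol%), toluene (0.02 M), 70 °C, argon sparge; then 0 °C, BH3·THF (4 equiv), 0 to 25 °C; then aq NaOH (3 M), 30% H2O2, 0 to 25 °C
Reagents that add atoms: borane–tetrahydrofuran, B.C1CCOC1 (boron is held in 9 only); hydrogen peroxide, OO (oxygen of the C4 hydroxyl)
Why: Ring-closing olefin metathesis followed in the same flask by hydroboration–oxidation. The ruthenium benzylidene exchanges onto the terminal styrene carbon (the future C4), the new carbene, held near by the ortho ether oxygen O1, adds [2+2] to the 1,1-disubstituted enol ether and cycloreverts, which expels ethene and closes the six-membered ring C (O1–C2–C3=C4–C4a–C8a) by forming C3=C4; this is the enol-ether variant of the ring-closing metathesis in routine use for 2H-chromenes and cyclic enol ethers. Borane then adds syn across C3=C4 as it does to 1-alkoxycycloalkenes and glycals: boron to C4 (β to the enol oxygen and the only olefin carbon that carries hydrogen), hydrogen to C3. The C2 aryl group is pseudo-axial in the 2H-chromene (it avoids the 3-benzyloxy group) and blocks one face, so H and B both enter trans to it: C3 ends with its benzyloxy group cis to the aryl (3R) and C4, after oxidation with retention, with its hydroxyl trans to it (4S), i.e. 2,3-cis-3,4-trans. The selectivities needed are loading of ruthenium on the styrene and not on the enol ether (secured by the 1,1-disubstitution of the enol ether), boron on C4 and not C3 (secured by the enol oxygen and by C3 being fully substituted) and survival of the β-alkoxyborane (0 °C, immediate oxidation); 8 is not isolated because cyclic enol ethers hydrolyse on silica.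

Step 7
Reactants: 10 (2R,3R,4S)-3,7,8-tris(benzyloxy)-2-[3,4-bis(benzyloxy)phenyl]chroman-4-ol
Product: 11 (2R,3S)-3,7,8-tris(benzyloxy)-2-[3,4-bis(benzyloxy)phenyl]chroman-4-one (2,3-cis)
Conditions: Dess–Martin periodinane (1.5 equiv), pyridine, CH2Cl2, 0 to 25 °C
Reagents that add atoms: none
Why: Dess–Martin oxidation of the benzylic alcohol under buffered, non-enolising conditions; the equatorial C3–H overlaps poorly with the carbonyl, so the 2,3-cis arrangement should be kept.

Step 8
Reactants: 10 (2R,3R,4S)-3,7,8-tris(benzyloxy)-2-[3,4-bis(benzyloxy)phenyl]chroman-4-ol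
Product: 12 (2R,3R,4S)-3,4,7,8-tetrakis(benzyloxy)-2-[3,4-bis(benzyloxy)phenyl]chromane
Conditions: NaH (1.5 equiv), BnBr (1.5 equiv), Bu4NI (cat.), DMF, 0 to 25 °C
Reagents that add atoms: benzyl bromide, BrCc1ccccc1
Why: Williamson etherification; the C4 benzyl ether tolerates the aryllithium chemistry and leaves with the other benzyl groups in the last step.

Step 9
Reactants: 12 (2R,3R,4S)-3,4,7,8-tetrakis(benzyloxy)-2-[3,4-bis(benzyloxy)phenyl]chromane
Product: 13 (2R,3R,4S)-6-bromo-3,4,7,8-tetrakis(benzyloxy)-2-[3,4-bis(benzyloxy)phenyl]chromane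
Conditions: NBS (1.05 equiv), DMF, −20 to 0 °C, dark
Reagents that add atoms: N-bromosuccinimide, O=C1CCC(=O)N1Br
Why: Electrophilic aromatic bromination at C6, the only ring carbon that is ortho to one ether oxygen (O7) and para to another (O1); the B ring has a single para oxygen per position and should react more slowly.

Step 10
Reactants: 13 (2R,3R,4S)-6-bromo-3,4,7,8-tetrakis(benzyloxy)-2-[3,4-bis(benzyloxy)phenyl]chromane; 11 (2R,3S)-3,7,8-tris(benzyloxy)-2-[3,4-bis(benzyloxy)phenyl]chroman-4-one
Product: 16 4-aryl-chroman-4-ol dimer (C4 epimers of the upper ring), via aryllithium 14 (not isolated), via arylcerium dichloride 15 (not isolated)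
Conditions: 13, t-BuLi (2.1 equiv), THF, −78 °C; CeCl3 (1.5 equiv, anhydrous slurry in THF), −78 °C; then 11, −78 to −40 °C; pH 7 buffer
Reagents that add atoms: tert-butyllithium, [Li]C(C)(C)C (lithium in 14 only); cerium trichloride, Cl[Ce](Cl)Cl (cerium and chlorine in 15 only)
Why: Bromine–lithium exchange, transmetalation to the weakly basic organocerium and 1,2-addition to the aryl ketone, the usual way to add aryl metals to enolisable flavanone-type ketones; the configuration of the new carbinol carbon is of no consequence because it is erased in step 11.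

Step 11
Reactants: 16 4-aryl-chroman-4-ol dimer (C4 epimers of the upper ring)
Product: 18 undeca-O-benzyl ether of 19 (upper chroman 2R,3R and C4 aryl cis to both the 3-benzyloxy and the 2-aryl group; lower chroman 2R,3R,4S), via diarylmethyl cation 17 (not isolated)
Conditions: Et3SiH (5 equiv), CF3CO2H (3 equiv), CH2Cl2, −40 °C
Reagents that add atoms: trifluoroacetic acid, OC(=O)C(F)(F)F (counter-ion of 17 only)
Why: Ionic hydrogenation: the tertiary, doubly benzylic alcohol ionises far more readily than the secondary C4 benzyl ether of the lower unit, and in cation 17 the 3-benzyloxy group is axial (2-aryl equatorial, no clash with the C4 aryl), so the silane hydride enters trans to it and the C4 aryl ends cis to the 3-oxygen and the 2-aryl group (all-cis upper ring).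

Step 12
Reactants: 18 undeca-O-benzyl ether of 19
Product: 19 (2R,3R,4R)-2-(3,4-dihydroxyphenyl)-4-[(2R,3R,4S)-2-(3,4-dihydroxyphenyl)-3,4,7,8-tetrahydroxychroman-6-yl]chroman-3,7,8-triol (upper ring 2,3-cis-3,4-cis; lower ring 2,3-cis-3,4-trans)
Conditions: H2 (1 atm), Pd(OH)2/C, THF/MeOH (1:1), degassed, 25 °C
Reagents that add atoms: none
Why: Hydrogenolysis of the eleven O-benzyl ethers under neutral conditions, as in the last step of proanthocyanidin syntheses; the benzylic C4–OH of the lower unit and the interflavan bond should survive without acid.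

**Compound list**

1 | 2,3,4-trihydroxybenzaldehyde | O=Cc1ccc(O)c(O)c1O | starting material
2 | 3,4-bis(benzyloxy)-2-hydroxybenzaldehyde | O=Cc1ccc(OCc2ccccc2)c(OCc2ccccc2)c1O | intermediate
3 | (3,4-dihydroxyphenyl)acetic acid | OC(=O)Cc1ccc(O)c(O)c1 | starting material
4 | benzyl 2-[3,4-bis(benzyloxy)phenyl]acetate | O=C(Cc1ccc(OCc2ccccc2)c(OCc2ccccc2)c1)OCc1ccccc1 | intermediate
5 | benzyl 2-[3,4-bis(benzyloxy)phenyl]-2-diazoacetate | [N-]=[N+]=C(C(=O)OCc1ccccc1)c1ccc(OCc2ccccc2)c(OCc2ccccc2)c1 | intermediate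
6 | benzyl (2R)-2-[3,4-bis(benzyloxy)phenyl]-2-[2,3-bis(benzyloxy)-6-formylphenoxy]acetate | O=Cc1ccc(OCc2ccccc2)c(OCc2ccccc2)c1O[C@@H](C(=O)OCc1ccccc1)c1ccc(OCc2ccccc2)c(OCc2ccccc2)c1 | intermediate
7 | 1,2-bis(benzyloxy)-3-{[(1R)-2-(benzyloxy)-1-[3,4-bis(benzyloxy)phenyl]prop-2-en-1-yl]oxy}-4-ethenylbenzene | C=Cc1ccc(OCc2ccccc2)c(OCc2ccccc2)c1O[C@@H](C(=C)OCc1ccccc1)c1ccc(OCc2ccccc2)c(OCc2ccccc2)c1 | intermediate
8 | (2R)-3,7,8-tris(benzyloxy)-2-[3,4-bis(benzyloxy)phenyl]-2H-chromene (cyclic enol ether) | c1cc2c(c(OCc3ccccc3)c1OCc1ccccc1)O[C@H](c1ccc(OCc3ccccc3)c(OCc3ccccc3)c1)C(OCc1ccccc1)=C2 | intermediate (not isolated)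
9 | C4 alkylborane of 8: boron on C4 and hydrogen on C3, both on the face opposite the 2-aryl group | c1cc2c(c(OCc3ccccc3)c1OCc1ccccc1)O[C@H](c1ccc(OCc3ccccc3)c(OCc3ccccc3)c1)[C@H](OCc1ccccc1)[C@H]2B | intermediate (not isolated)
10 | (2R,3R,4S)-3,7,8-tris(benzyloxy)-2-[3,4-bis(benzyloxy)phenyl]chroman-4-ol (2,3-cis-3,4-trans) | c1cc2c(c(OCc3ccccc3)c1OCc1ccccc1)O[C@H](c1ccc(OCc3ccccc3)c(OCc3ccccc3)c1)[C@H](OCc1ccccc1)[C@H]2O | intermediate
11 | (2R,3S)-3,7,8-tris(benzyloxy)-2-[3,4-bis(benzyloxy)phenyl]chroman-4-one (2,3-cis) | c1cc2c(c(OCc3ccccc3)c1OCc1ccccc1)O[C@H](c1ccc(OCc3ccccc3)c(OCc3ccccc3)c1)[C@H](OCc1ccccc1)C2=O | intermediate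
12 | (2R,3R,4S)-3,4,7,8-tetrakis(benzyloxy)-2-[3,4-bis(benzyloxy)phenyl]chromane | c1cc2c(c(OCc3ccccc3)c1OCc1ccccc1)O[C@H](c1ccc(OCc3ccccc3)c(OCc3ccccc3)c1)[C@H](OCc1ccccc1)[C@H]2OCc1ccccc1 | intermediate
13 | (2R,3R,4S)-6-bromo-3,4,7,8-tetrakis(benzyloxy)-2-[3,4-bis(benzyloxy)phenyl]chromane | Brc1cc2c(c(OCc3ccccc3)c1OCc1ccccc1)O[C@H](c1ccc(OCc3ccccc3)c(OCc3ccccc3)c1)[C@H](OCc1ccccc1)[C@H]2OCc1ccccc1 | intermediate
14 | C6 aryllithium of 12 | [Li]c1cc2c(c(OCc3ccccc3)c1OCc1ccccc1)O[C@H](c1ccc(OCc3ccccc3)c(OCc3ccccc3)c1)[C@H](OCc1ccccc1)[C@H]2OCc1ccccc1 | intermediate (not isolated)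
15 | C6 arylcerium dichloride of 12 | Cl[Ce](Cl)c1cc2c(c(OCc3ccccc3)c1OCc1ccccc1)O[C@H](c1ccc(OCc3ccccc3)c(OCc3ccccc3)c1)[C@H](OCc1ccccc1)[C@H]2OCc1ccccc1 | intermediate (not isolated)
16 | (2R,3S)-3,7,8-tris(benzyloxy)-2-[3,4-bis(benzyloxy)phenyl]-4-{(2R,3R,4S)-3,4,7,8-tetrakis(benzyloxy)-2-[3,4-bis(benzyloxy)phenyl]chroman-6-yl}chroman-4-ol, C4 of the upper ring as either epimer | c1cc2c(c(OCc3ccccc3)c1OCc1ccccc1)O[C@H](c1ccc(OCc3ccccc3)c(OCc3ccccc3)c1)[C@H](OCc1ccccc1)C2(O)c1cc2c(c(OCc3ccccc3)c1OCc1ccccc1)O[C@H](c1ccc(OCc3ccccc3)c(OCc3ccccc3)c1)[C@H](OCc1ccccc1)[C@H]2OCc1ccccc1 | intermediate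
17 | chroman-4-ylium cation of 16 (upper C4 cationic, carrying both aryl rings), trifluoroacetate | c1cc2c(c(OCc3ccccc3)c1OCc1ccccc1)O[C@H](c1ccc(OCc3ccccc3)c(OCc3ccccc3)c1)[C@H](OCc1ccccc1)[C+]2c1cc2c(c(OCc3ccccc3)c1OCc1ccccc1)O[C@H](c1ccc(OCc3ccccc3)c(OCc3ccccc3)c1)[C@H](OCc1ccccc1)[C@H]2OCc1ccccc1.[O-]C(=O)C(F)(F)F | intermediate (not isolated)
18 | undeca-O-benzyl ether of 19 (upper ring 2,3-cis-3,4-cis, lower ring 2,3-cis-3,4-trans) | c1cc2c(c(OCc3ccccc3)c1OCc1ccccc1)O[C@H](c1ccc(OCc3ccccc3)c(OCc3ccccc3)c1)[C@H](OCc1ccccc1)[C@@H]2c1cc2c(c(OCc3ccccc3)c1OCc1ccccc1)O[C@H](c1ccc(OCc3ccccc3)c(OCc3ccccc3)c1)[C@H](OCc1ccccc1)[C@H]2OCc1ccccc1 | intermediate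
19 | (2R,3R,4R)-2-(3,4-dihydroxyphenyl)-4-[(2R,3R,4S)-2-(3,4-dihydroxyphenyl)-3,4,7,8-tetrahydroxychroman-6-yl]chroman-3,7,8-triol | Oc1ccc([C@H]2Oc3c(ccc(O)c3O)[C@@H](c3cc4c(c(O)c3O)O[C@H](c3ccc(O)c(O)c3)[C@H](O)[C@H]4O)[C@H]2O)cc1O | target

**Step count and risks**

Total steps: 12. Longest linear sequence: 10 steps (3 → 4 → 5 → 6 → 7 → 10 → 12 → 13 → 16 → 18 → 19; steps 2, 3, 4, 5, 6, 8, 9, 10, 11, 12).

Steps most likely to fail:

Step 10. The aryl metal may deprotonate ketone 11 at C3 instead of adding (the enolate can then expel the ring oxygen and open ring C), and attack of a hindered aryl metal on a hindered, electron-rich carbonyl may be slow. The fallback sets out from 11 and 13 and uses the enolate on purpose. Ketone 11 is deprotonated with KHMDS in THF at −78 °C in the presence of PhNTf2, where trapping should outrun ring opening, to give the enol triflate F1. Bromide 13 is converted by Miyaura borylation (B2pin2, Pd(dppf)Cl2, KOAc, dioxane, 80 °C) into the pinacol boronate F2. Suzuki–Miyaura coupling of F1 with F2 (Pd(OAc)2, SPhos, K3PO4, toluene/water, 60 °C) should give the tetrasubstituted 4-aryl enol ether F3. Syn hydrogenation of F3 with [Ir(cod)(PCy3)(py)]PF6 and H2 in CH2Cl2 from the face opposite the 2-aryl group delivers H-3 and H-4 together, which is the all-cis arrangement, and the route is rejoined at 18 (16 and step 11 are bypassed).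

Step 11. The cation may lose the C3 proton and be re-protonated with loss of the C3 configuration, the C4 benzyl ether of the lower unit may ionise as well, or hydride may be delivered to the wrong face. The fallback sets out from 16 and comes back at 19 without any acid. The tertiary, doubly benzylic hydroxyl is removed by hydrogenolysis on palladium in the final operation together with the benzyl ethers (H2, Pd(OH)2/C, THF/MeOH, 25 °C). Benzylic C–O hydrogenolysis on palladium goes with inversion, and the organocerium is expected to have added trans to the axial 3-benzyloxy group, so the hydroxyl sits cis to it and inversion leads to the same all-cis upper ring. No new compound is made (F0).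

Step 4. Enantiofacial control in the proton shift of the palladium-bound ylide may be poor with a hindered, internally hydrogen-bonded phenol, and the carbene may be captured by the formyl oxygen. The fallback sets out from 5 and comes back at 6. Diazo ester 5 is oxidised with dimethyldioxirane (acetone, 0 °C) to the α-keto ester F4. Asymmetric transfer hydrogenation (RuCl(p-cymene)[(R,R)-TsDPEN] or its antipode, whichever gives the S alcohol, HCO2H/Et3N, 25 °C) gives the (S)-mandelate F5. Mitsunobu etherification of F5 with phenol 2 (PPh3, DIAD, toluene, 0 °C) proceeds with inversion at the benzylic carbon and should give the R ester 6.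

**Further compounds**

F1 | step 10 | (2R)-3,7,8-tris(benzyloxy)-2-[3,4-bis(benzyloxy)phenyl]-2H-chromen-4-yl trifluoromethanesulfonate | c1cc2c(c(OCc3ccccc3)c1OCc1ccccc1)O[C@H](c1ccc(OCc3ccccc3)c(OCc3ccccc3)c1)C(OCc1ccccc1)=C2OS(=O)(=O)C(F)(F)F
F2 | step 10 | C6 pinacol boronate of 12 (Bpin in place of Br of 13) | CC1(C)OB(OC1(C)C)c1cc2c(c(OCc3ccccc3)c1OCc1ccccc1)O[C@H](c1ccc(OCc3ccccc3)c(OCc3ccccc3)c1)[C@H](OCc1ccccc1)[C@H]2OCc1ccccc1
F3 | step 10 | 3,4-didehydro analogue of 18 (upper ring a 3-benzyloxy-4-aryl-2H-chromene) | c1cc2c(c(OCc3ccccc3)c1OCc1ccccc1)O[C@H](c1ccc(OCc3ccccc3)c(OCc3ccccc3)c1)C(OCc1ccccc1)=C2c1cc2c(c(OCc3ccccc3)c1OCc1ccccc1)O[C@H](c1ccc(OCc3ccccc3)c(OCc3ccccc3)c1)[C@H](OCc1ccccc1)[C@H]2OCc1ccccc1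
F0 | step 11 | none | none
F4 | step 4 | benzyl 2-[3,4-bis(benzyloxy)phenyl]-2-oxoacetate | O=C(C(=O)OCc1ccccc1)c1ccc(OCc2ccccc2)c(OCc2ccccc2)c1
F5 | step 4 | benzyl (2S)-2-[3,4-bis(benzyloxy)phenyl]-2-hydroxyacetate | O[C@H](C(=O)OCc1ccccc1)c1ccc(OCc2ccccc2)c(OCc2ccccc2)c1
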